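The rate constants stand for no real mixture; the run is a simulation.

One unit of starting material charged to this flask ends in one of three places: in quenched substrate, in homo dimer, or in a pool of starting material, intermediate and product that pass into each other.

starting material 10 mM; protic impurity 0.500 mM; time 6.0 min

    2 starting material → homo dimer (k1 = 3.48 M⁻¹ s⁻¹)
    starting material + protic impurity → quenched substrate (k2 = 1650 M⁻¹ s⁻¹)
    intermediate ⇌ product (K3 = 2.95, k3 = 0.937 s⁻¹)
    starting material ⇌ intermediate (K4 = 9.75, k4 = 0.263 s⁻¹)

- part of the starting material gone at 6.0 min
- the product standing at 6.0 min, as a percentage of the starting material charged
- the intermediate standing at 6.0 min, as a percentage of the starting material charged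

- percent here means starting material units held: one homo dimer counts as two
- two of one species on the left: rate k times its square, two consumed each time
- run time (flask): 6.0 min

I froze the composition of that pool. The relaxation half-life of starting material and intermediate, 2.39 s, and the forward half-life of intermediate, 0.74 s, are both far shorter than the 6.0 min run, so I took both balances as standing. The weights summed to 39.5:

- starting material: weight 1, share 2.53%
- intermediate: weight 9.75, share 24.7%
- product: weight 28.8, share 72.8%

The first row told me that conversion would say little about the pool's size. The second told me that intermediate would not drain away: a quarter of the pool stays there. The third is the rule I carried: the product share of the pool, product's weight over the sum of the weights.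

That left the size of the pool. The protic impurity meets starting material in excess, so I gave it a pseudo-first-order rate constant of 16.5 s⁻¹, far above the 0.263 s⁻¹ of the path to intermediate, and I charged its full 5.00% first. Dimerisation then starts at 0.265 of that path's rate and falls with the fraction remaining; integrating this race cost 10.3%. My pool was 84.7%, giving 97.9% conversion, 61.7% product and 20.9% intermediate.

The forecast gave 97.9%, 60.4% and 20.5%, its product lower than mine, holding the three “effectively at equilibrium”.

The flask gave 97.9%, 60.6% and 20.6%, with quenched substrate 5.00% and homo dimer 11.7%, so its pool was 83.3%, and 72.8% of that is 60.6%. At the end of this flask, the first half-life of starting material by dimerisation, 11.4 min, was far longer than the 2.39 s relaxation. Product in this flask stood at 61.4% after 0.600 min and 54.2% after 60.0 min. The neighbour flask with 2.5 mM of starting material held 20.0% quenched substrate and 2.44% homo dimer, so the same share predicts 56.5%, and its product stood at 56.5%.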